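**Retrosynthetic overview**
1. Numbering (decahydronaphthalene): ring A = C4a–C5–C6–C7–C8–C8a (C8 carries CH3 and the aryloxy oxygen, C4a the angular CH3); ring B = C8a–C1–C2–C3–C4–C4a (C2 carries C(CH3)2OH); the ring fusion is cis.
2. Aryl ether: the C8 tertiary alkoxide displaces fluoride from a 2-aryloxy-6-fluorobenzaldehyde (SNAr); the formyl group then becomes the phenol (Dakin-type oxidation), the allyl groups replace two aryl bromides (Stille), and the C2 ester becomes C(CH3)2OH last.
3. C2–H is set by hydrogenation of the ring B enoates directed by the C8 hydroxyl (both alkene regioisomers converge); C8 is set by methyl addition to the convex face of a cis-fused C8 ketone.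
4. Ring B is closed at the C1–C8a bond by an enantioselective conjugate methylation / Michael ring closure of an achiral 3-alkylcyclohex-2-enone carrying a 2-substituted acrylate; this step also sets C4a and C8a. Ring order: ring A purchased (as 3-ethoxycyclohexenone), ring B in the key step, both benzene rings purchased.
5. Enabling feature: C8a lies between the oxygen-bearing C8 (a ketone carbon in the precursor) and the methyl-bearing quaternary C4a, so conjugate methylation at C4a creates the enolate exactly at C8a; C1 is the CH2 next to C2, whose side chain can be an ester, so C1 is the β-carbon of an acrylate.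

Key step: step 3

Remark: the SMILES defines a cis-fused decalin (C4a methyl and C8a hydrogen on the same face; 2R,4aR,8R,8aS), and the route is built for it; the enantiomer of the phosphoramidite ligand in step 3 is to be chosen so that it gives 4aR.

**Step 1**
Reactants: 1 3-ethoxycyclohex-2-en-1-one
Product: 3 3-ethenylcyclohex-2-en-1-one, via bromomagnesium 3-ethoxy-1-ethenylcyclohex-2-en-1-olate 2 (not isolated)
Conditions: CH2=CHMgBr, THF, 0 °C; then 1 M HCl, 0 → 20 °C
Reagents that add atoms: vinylmagnesium bromide, C=C[Mg]Br; water, O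
Why: The Grignard reagent adds 1,2 to the vinylogous ester and aqueous acid then hydrolyses the enol ether and eliminates water with transposition of the carbonyl group (Stork–Danheiser sequence), which gives the 3-substituted enone.

**Step 2**
Reactants: 3 3-ethenylcyclohex-2-en-1-one; 4 tert-butyl 2-(diethoxyphosphoryl)acetate
Product: 6 tert-butyl 2-methylidene-4-(3-oxocyclohex-1-en-1-yl)butanoate, via tert-butyl 2-(diethoxyphosphoryl)-4-(3-oxocyclohex-1-en-1-yl)butanoate 5 (not isolated)
Conditions: t-BuOK (10 mol %), THF, 0 → 20 °C; then 37% aq. CH2O, K2CO3, 50 °C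
Reagents that add atoms: formaldehyde, C=O
Why: The phosphonoacetate anion adds in a base-catalysed 1,6-conjugate (vinylogous Michael) addition to the unhindered terminal carbon of the dienone, and the resulting α-alkyl phosphonate is methylenated with formaldehyde in a Horner–Wadsworth–Emmons reaction, which builds the 2-substituted acrylate.

**Step 3**
Reactants: 6 tert-butyl 2-methylidene-4-(3-oxocyclohex-1-en-1-yl)butanoate
Product: 9 tert-butyl (4aR,8aS)-4a-methyl-8-oxodecahydronaphthalene-2-carboxylate (cis-fused; both C2 epimers), via dimethylaluminium cyclohexenolate 7 (not isolated), via dimethylaluminium ketene acetal 8 (not isolated)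
Conditions: Me3Al (2 equiv), Cu(O2C-C4H3S) (copper thiophene-2-carboxylate, 5 mol %), binaphthol bis(1-phenylethyl)amine phosphoramidite (10 mol %), Et2O, −30 °C; then THF, −30 → 20 °C; aq. potassium sodium tartrate (KNaC4H4O6)
Reagents that add atoms: trimethylaluminium, C[Al](C)C
Why: Copper-catalysed enantioselective 1,4-transfer of methyl from Me3Al to the β-carbon of the 3-alkylcyclohexenone creates C4a and, regiospecifically, the aluminium enolate 7 whose nucleophilic carbon is the future C8a; this enolate then adds to the unsubstituted CH2 terminus of the tethered 2-alkyl acrylate (assisted by excess Me3Al as Lewis acid) to give ester enolate 8, which is protonated on work-up. The closest known reaction type is the copper-catalysed asymmetric conjugate addition to a cyclic enone followed by intramolecular Michael trapping of the metal enolate (Michael-initiated ring closure). Ring B closes in the 6-endo-trig mode, C1 being the only electrophilic acrylate position within reach of C8a. C4a (R) is controlled by the chiral copper–phosphoramidite catalyst; C8a (S) is controlled by the substrate, because the three-atom tether on C4a can reach the enolate carbon only from its own face with axial bond formation, which gives the cis fusion; C2 forms without control on protonation and is corrected in steps 5 and 6. The step needs methyl transfer to the enone and not to the acrylate, which rests on the preferential activation of the ketone by aluminium and the low reactivity of ester acceptors under these conditions, and conjugate rather than acyl attack on the ester, which the tert-butyl group secures.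

**Step 4**
Reactants: 9 tert-butyl (4aR,8aS)-4a-methyl-8-oxodecahydronaphthalene-2-carboxylate
Product: 10 tert-butyl (4aR,8R,8aS)-8-hydroxy-4a,8-dimethyldecahydronaphthalene-2-carboxylate (both C2 epimers)
Conditions: MeLi, CeCl3, THF, −78 °C; aq. NH4Cl
Reagents that add atoms: methyllithium, C[Li]
Why: 1,2-Addition of the weakly basic organocerium reagent to the ketone should come from the convex face of the cis-decalone (equatorial attack anti to ring B, the axial path being blocked by the syn-axial C4 methylene) and so give the 8R carbinol with oxygen cis to C1, without enolisation toward C8a and without touching the tert-butyl ester.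

**Step 5**
Reactants: 10 tert-butyl (4aR,8R,8aS)-8-hydroxy-4a,8-dimethyldecahydronaphthalene-2-carboxylate
Product: 11 tert-butyl (4aR,8R,8aS)-8-hydroxy-4a,8-dimethyl-2-(phenylselanyl)decahydronaphthalene-2-carboxylate
Conditions: LiN(i-Pr)2 (2.2 equiv), THF, −78 → −30 °C; PhSeBr, −78 °C; AcOH quench at −78 °C
Reagents that add atoms: phenylselanyl bromide, Br[Se]c1ccccc1
Why: α-Selenenylation of the ester enolate, formed beside the lithium alkoxide with two equivalents of amide base, converts both C2 epimers of 10 into one constitution, and the configuration of the selenium-bearing carbon is of no consequence because that centre is removed in step 6.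

**Step 6**
Reactants: 11 tert-butyl (4aR,8R,8aS)-8-hydroxy-4a,8-dimethyl-2-(phenylselanyl)decahydronaphthalene-2-carboxylate
Product: 14 tert-butyl (2R,4aR,8R,8aS)-8-hydroxy-4a,8-dimethyldecahydronaphthalene-2-carboxylate, via C2=C3 enoate 12 (not isolated), via C1=C2 enoate 13 (not isolated)
Conditions: 30% H2O2, pyridine, CH2Cl2, 0 → 20 °C; aqueous wash and passage through a short silica pad without separation of the enoates; then H2 (1 atm), [Ir(cod)(PCy3)(py)]PF6 (5 mol %), CH2Cl2, 20 °C
Reagents that add atoms: none
Why: Oxidation to the selenoxide and syn-elimination toward C3 or C1 should give the two conjugated enoates 12 and 13, and in the following hydroxyl-directed hydrogenation the cationic iridium catalyst, held by the C8 hydroxyl on the concave face under ring B, adds hydrogen to either double bond from that face, so that hydrogen enters C2 cis to the C8 oxygen and both isomers converge on the 2R ester (ester trans to C8 across ring B).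

**Step 7**
Reactants: 15 4-bromo-2,6-difluorobenzaldehyde; 16 4-bromophenol
Product: 17 4-bromo-2-(4-bromophenoxy)-6-fluorobenzaldehyde
Conditions: K2CO3, DMF, 0 → 20 °C
Reagents that add atoms: none
Why: In this SNAr reaction the phenoxide displaces one fluoride ortho to the formyl group, the first aryloxy group deactivates the ring so that monosubstitution is expected, and bromide is a far poorer leaving group than fluoride.

**Step 8**
Reactants: 14 tert-butyl (2R,4aR,8R,8aS)-8-hydroxy-4a,8-dimethyldecahydronaphthalene-2-carboxylate; 17 4-bromo-2-(4-bromophenoxy)-6-fluorobenzaldehyde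
Product: 18 tert-butyl (2R,4aR,8R,8aS)-8-[5-bromo-3-(4-bromophenoxy)-2-formylphenoxy]-4a,8-dimethyldecahydronaphthalene-2-carboxylate
Conditions: KN(SiMe3)2, THF, −78 → 0 °C; then 17, 0 → 20 °C
Reagents that add atoms: none
Why: SNAr of the potassium tertiary alkoxide at the remaining fluoride ortho to the formyl group (fluoride leaves far faster than aryloxide or bromide) makes the hindered ether without breaking the C8–O bond, so the C8 configuration is kept, and the 2R ester, being trans to the alkoxide, cannot lactonise.

**Step 9**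
Reactants: 18 tert-butyl (2R,4aR,8R,8aS)-8-[5-bromo-3-(4-bromophenoxy)-2-formylphenoxy]-4a,8-dimethyldecahydronaphthalene-2-carboxylate
Product: 20 tert-butyl (2R,4aR,8R,8aS)-8-[5-bromo-3-(4-bromophenoxy)-2-hydroxyphenoxy]-4a,8-dimethyldecahydronaphthalene-2-carboxylate, via aryl formate 19 (not isolated)
Conditions: mCPBA, CH2Cl2, 0 → 20 °C; then K2CO3 (cat.), MeOH
Reagents that add atoms: mCPBA (3-chloroperoxybenzoic acid), OOC(=O)c1cccc(Cl)c1
Why: Baeyer–Villiger oxidation of the electron-rich 2,6-dioxygenated benzaldehyde with aryl migration (Dakin-type) gives the formate, which is methanolysed to the phenol, and no alkene is present yet to compete for the peracid.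

**Step 10**
Reactants: 20 tert-butyl (2R,4aR,8R,8aS)-8-[5-bromo-3-(4-bromophenoxy)-2-hydroxyphenoxy]-4a,8-dimethyldecahydronaphthalene-2-carboxylate
Product: 21 tert-butyl (2R,4aR,8R,8aS)-8-{2-hydroxy-5-(prop-2-en-1-yl)-3-[4-(prop-2-en-1-yl)phenoxy]phenoxy}-4a,8-dimethyldecahydronaphthalene-2-carboxylate
Conditions: allylSnBu3 (3 equiv), Pd2(dba)3 (5 mol %), P(t-Bu)3 (12 mol %), CsF, dioxane, 80 °C
Reagents that add atoms: allyltributylstannane, C=CC[Sn](CCCC)(CCCC)CCCC
Why: Twofold Stille coupling of the two aryl bromides with the allylstannane under a bulky-phosphine palladium catalyst with fluoride activation should be mild enough to leave the allyl groups unconjugated and the free phenol and the tertiary ether intact.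

**Step 11**
Reactants: 21 tert-butyl (2R,4aR,8R,8aS)-8-{2-hydroxy-5-(prop-2-en-1-yl)-3-[4-(prop-2-en-1-yl)phenoxy]phenoxy}-4a,8-dimethyldecahydronaphthalene-2-carboxylate
Product: 23 2-[(2R,4aR,8R,8aS)-8-{2-hydroxy-5-(prop-2-en-1-yl)-3-[4-(prop-2-en-1-yl)phenoxy]phenoxy}-4a,8-dimethyldecahydronaphthalen-2-yl]propan-2-ol, via methyl ketone 22 (not isolated)
Conditions: MeLi (6 equiv), CeCl3 (6 equiv), THF, −78 → 0 °C; aq. NH4Cl
Reagents that add atoms: methyllithium, C[Li]
Why: Double addition of the non-basic methylcerium reagent to the tert-butyl ester through methyl ketone 22 gives the tertiary alcohol without enolisation at C2 (one equivalent is consumed by the phenol), which completes the target.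

**Compound list**
1 | 3-ethoxycyclohex-2-en-1-one | CCOC1=CC(=O)CCC1 | starting material
2 | bromomagnesium 3-ethoxy-1-ethenylcyclohex-2-en-1-olate | CCOC1=CC(C=C)(O[Mg]Br)CCC1 | intermediate
3 | 3-ethenylcyclohex-2-en-1-one | C=CC1=CC(=O)CCC1 | intermediate
4 | tert-butyl 2-(diethoxyphosphoryl)acetate | CCOP(=O)(OCC)CC(=O)OC(C)(C)C | starting material
5 | tert-butyl 2-(diethoxyphosphoryl)-4-(3-oxocyclohex-1-en-1-yl)butanoate | CCOP(=O)(OCC)C(CCC1=CC(=O)CCC1)C(=O)OC(C)(C)C | intermediate
6 | tert-butyl 2-methylidene-4-(3-oxocyclohex-1-en-1-yl)butanoate | C=C(CCC1=CC(=O)CCC1)C(=O)OC(C)(C)C | intermediate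
7 | dimethylaluminium enolate of tert-butyl 2-methylidene-4-[(1R)-1-methyl-3-oxocyclohexyl]butanoate (enolate C=C toward ring C2) | C=C(CC[C@@]1(C)CCCC(O[Al](C)C)=C1)C(=O)OC(C)(C)C | intermediate
8 | dimethylaluminium tert-butyl ketene acetal (C2 ester enolate) of 9, (4aR,8aS) | O=C1CCC[C@]2(C)CCC(=C(O[Al](C)C)OC(C)(C)C)C[C@@H]21 | intermediate
9 | tert-butyl (4aR,8aS)-4a-methyl-8-oxodecahydronaphthalene-2-carboxylate, both C2 epimers | O=C1CCC[C@]2(C)CCC(C(=O)OC(C)(C)C)C[C@@H]21 | intermediate
10 | tert-butyl (4aR,8R,8aS)-8-hydroxy-4a,8-dimethyldecahydronaphthalene-2-carboxylate, both C2 epimers | O[C@]1(C)CCC[C@]2(C)CCC(C(=O)OC(C)(C)C)C[C@@H]21 | intermediate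
11 | tert-butyl (4aR,8R,8aS)-8-hydroxy-4a,8-dimethyl-2-(phenylselanyl)decahydronaphthalene-2-carboxylate | O[C@]1(C)CCC[C@]2(C)CCC([Se]c3ccccc3)(C(=O)OC(C)(C)C)C[C@@H]21 | intermediate
12 | tert-butyl (4aR,8R,8aS)-8-hydroxy-4a,8-dimethyl-1,4,4a,5,6,7,8,8a-octahydronaphthalene-2-carboxylate | O[C@]1(C)CCC[C@]2(C)CC=C(C(=O)OC(C)(C)C)C[C@@H]21 | intermediate
13 | tert-butyl (4aR,8R,8aS)-8-hydroxy-4a,8-dimethyl-3,4,4a,5,6,7,8,8a-octahydronaphthalene-2-carboxylate | O[C@]1(C)CCC[C@]2(C)CCC(C(=O)OC(C)(C)C)=C[C@@H]21 | intermediate
14 | tert-butyl (2R,4aR,8R,8aS)-8-hydroxy-4a,8-dimethyldecahydronaphthalene-2-carboxylate | O[C@]1(C)CCC[C@]2(C)CC[C@@H](C(=O)OC(C)(C)C)C[C@@H]21 | intermediate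
15 | 4-bromo-2,6-difluorobenzaldehyde | O=Cc1c(F)cc(Br)cc1F | starting material
16 | 4-bromophenol | Oc1ccc(Br)cc1 | starting material
17 | 4-bromo-2-(4-bromophenoxy)-6-fluorobenzaldehyde | O=Cc1c(F)cc(Br)cc1Oc1ccc(Br)cc1 | intermediate
18 | tert-butyl (2R,4aR,8R,8aS)-8-[5-bromo-3-(4-bromophenoxy)-2-formylphenoxy]-4a,8-dimethyldecahydronaphthalene-2-carboxylate | O=Cc1c(O[C@]2(C)CCC[C@]3(C)CC[C@@H](C(=O)OC(C)(C)C)C[C@@H]32)cc(Br)cc1Oc1ccc(Br)cc1 | intermediate
19 | tert-butyl (2R,4aR,8R,8aS)-8-[5-bromo-3-(4-bromophenoxy)-2-(formyloxy)phenoxy]-4a,8-dimethyldecahydronaphthalene-2-carboxylate | O=COc1c(O[C@]2(C)CCC[C@]3(C)CC[C@@H](C(=O)OC(C)(C)C)C[C@@H]32)cc(Br)cc1Oc1ccc(Br)cc1 | intermediate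
20 | tert-butyl (2R,4aR,8R,8aS)-8-[5-bromo-3-(4-bromophenoxy)-2-hydroxyphenoxy]-4a,8-dimethyldecahydronaphthalene-2-carboxylate | Oc1c(O[C@]2(C)CCC[C@]3(C)CC[C@@H](C(=O)OC(C)(C)C)C[C@@H]32)cc(Br)cc1Oc1ccc(Br)cc1 | intermediate
21 | tert-butyl (2R,4aR,8R,8aS)-8-{2-hydroxy-5-(prop-2-en-1-yl)-3-[4-(prop-2-en-1-yl)phenoxy]phenoxy}-4a,8-dimethyldecahydronaphthalene-2-carboxylate | C=CCc1ccc(Oc2cc(CC=C)cc(O[C@]3(C)CCC[C@]4(C)CC[C@@H](C(=O)OC(C)(C)C)C[C@@H]43)c2O)cc1 | intermediate
22 | 1-[(2R,4aR,8R,8aS)-8-{2-hydroxy-5-(prop-2-en-1-yl)-3-[4-(prop-2-en-1-yl)phenoxy]phenoxy}-4a,8-dimethyldecahydronaphthalen-2-yl]ethan-1-one | C=CCc1ccc(Oc2cc(CC=C)cc(O[C@]3(C)CCC[C@]4(C)CC[C@@H](C(C)=O)C[C@@H]43)c2O)cc1 | intermediate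
23 | 2-[(2R,4aR,8R,8aS)-8-{2-hydroxy-5-(prop-2-en-1-yl)-3-[4-(prop-2-en-1-yl)phenoxy]phenoxy}-4a,8-dimethyldecahydronaphthalen-2-yl]propan-2-ol | C=CCc1ccc(Oc2cc(CC=C)cc(O[C@]3(C)CCC[C@]4(C)CC[C@@H](C(C)(C)O)C[C@@H]43)c2O)cc1 | target

**Step count and risks**
Total step count: 11. Longest linear sequence: 10 (steps 1–6 and 8–11); step 7 is a one-step side branch.

Steps most likely to fail:

1. Step 3. The aluminium enolate may close the ring too slowly, so that proton transfer between enolates or acyl attack on the ester competes, and some methyl may be transferred to the acrylate. The fallback sets out from 6: the same copper-catalysed methyl addition is quenched with TMSOTf to give tert-butyl 2-methylidene-4-[(1R)-1-methyl-3-(trimethylsilyloxy)cyclohex-2-en-1-yl]butanoate F1, which is isolated and cyclised with TiCl4 in CH2Cl2 at −78 °C (intramolecular Mukaiyama–Michael addition, cis fusion for the same geometric reason). It returns to the route at 9.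

2. Step 8. The very hindered alkoxide may attack the arene slowly while adding reversibly to the formyl group, which would leave time for base-induced epimerisation at C2 and attack on the ester. The fallback sets out from 14 and 15: the alkoxide is combined first with the more electrophilic and less encumbered difluoride 15 to give tert-butyl (2R,4aR,8R,8aS)-8-(5-bromo-3-fluoro-2-formylphenoxy)-4a,8-dimethyldecahydronaphthalene-2-carboxylate F2, and the 4-bromophenoxy group is then introduced with 16 and K2CO3 in DMF. It returns to the route at 18.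

3. Step 6. The hydroxyl may fail to hold the iridium on the concave face of the electron-poor trisubstituted alkenes, or selenium residues carried over from the elimination may deactivate the catalyst, which would give slow reduction or poor facial control at C2. The fallback sets out from 10 and replaces steps 5 and 6 by base equilibration with recycling. Silylation (TESOTf, 2,6-lutidine, CH2Cl2, −78 → −20 °C) gives tert-butyl (4aR,8R,8aS)-4a,8-dimethyl-8-(triethylsilyloxy)decahydronaphthalene-2-carboxylate F3 as the C2 mixture; the silyl group keeps the C8 oxygen from lactonising onto a cis C2 ester under base. Equilibration (t-BuOK, t-BuOH/THF) then interconverts the C2 epimers. The (2R) ester, tert-butyl (2R,4aR,8R,8aS)-4a,8-dimethyl-8-(triethylsilyloxy)decahydronaphthalene-2-carboxylate F4, has its ester equatorial in the chair–chair conformer that keeps both methyl groups equatorial on ring A, but that conformer holds the silyloxy group on the concave face, so only a modest preference can be counted on. F4 is therefore separated and the (2S) epimer is returned to the equilibration. Desilylation of F4 (Bu4NF, AcOH, THF) gives 14, where the fallback returns to the route.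

**Further compounds**
F1 | step 3 | tert-butyl 2-methylidene-4-[(1R)-1-methyl-3-(trimethylsilyloxy)cyclohex-2-en-1-yl]butanoate | C=C(CC[C@@]1(C)CCCC(O[Si](C)(C)C)=C1)C(=O)OC(C)(C)C
F2 | step 8 | tert-butyl (2R,4aR,8R,8aS)-8-(5-bromo-3-fluoro-2-formylphenoxy)-4a,8-dimethyldecahydronaphthalene-2-carboxylate | O=Cc1c(F)cc(Br)cc1O[C@]2(C)CCC[C@]3(C)CC[C@@H](C(=O)OC(C)(C)C)C[C@@H]32
F3 | step 6 | tert-butyl (4aR,8R,8aS)-4a,8-dimethyl-8-(triethylsilyloxy)decahydronaphthalene-2-carboxylate, both C2 epimers | CC[Si](CC)(CC)O[C@]1(C)CCC[C@]2(C)CCC(C(=O)OC(C)(C)C)C[C@@H]21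
F4 | step 6 | tert-butyl (2R,4aR,8R,8aS)-4a,8-dimethyl-8-(triethylsilyloxy)decahydronaphthalene-2-carboxylate | CC[Si](CC)(CC)O[C@]1(C)CCC[C@]2(C)CC[C@@H](C(=O)OC(C)(C)C)C[C@@H]21
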